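Remarks and assumptions (chemistry only):
- Numbering is labdane-type: ring carbons C1–C10 (ring olefin C8=C9), side chain C11–C19 (C16 = lactone stereocentre, C19 = lactone C=O), C20 = CH2OH on C13, C21 = CH2OH on C17.
- Dr = (4aS,8aS)-2,5,5,8a-tetramethyl-3,4,4a,5,6,7,8,8a-octahydronaphthalen-1-yl.
- Both antipodes of the oxazoline–sulfonamide ligand of step 11 are taken as accessible; the one that directs the alkenyl group to the Si face of aldehyde 11 is used.

## The problem

The target (17) is a C25 butenolide terpenoid: a trans-decalin (5S,10S) with a tetrasubstituted C8=C9 bond, whose C9 carries a chain ending in a trisubstituted allylic alcohol and an (R)-4-(hydroxymethyl)butenolide. The ring system is not the hard part, because (+)-sclareolide (1) supplies C1–C12 and both ring stereocentres; the difficulty is in the side chain.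

- The C13=C14 bond must be built with C12 and C15 cis (C20 trans to C15).
- C16 lies eight bonds from the nearest ring stereocentre, so no substrate control is possible and it must be set by a reagent. It must also be set late, because C16–H is γ to the lactone carbonyl and epimerises through the 2-oxidofuran under base.
- Hydride reagents attack the lactone before an acyclic ester, so C20 cannot be brought to the alcohol level once the butenolide exists.
- The electron-rich C8=C9 bond excludes ozone, peracids, singlet oxygen and strong acid, and it must be placed cleanly among three possible olefin positions.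

Two features of the structure make the key step possible. C11 is bonded to C9 of the C8=C9 bond of ring B, so a radical at C11 is an allyl radical, and the carboxyl carbon that sclareolide carries on C11 can serve as its traceless precursor. The array C12–C13(C20)=C14 is the retron of an allyl-transposing addition to the Morita–Baylis–Hillman acetate of an acrylate (C12 = acrylate CH2, C13 = α-carbon, C20 = carboxyl carbon, C14 = former aldehyde carbon).

## Retrosynthesis

17 ⇒ 16. Only the C21–O–Si bond is cut. A single silyl ether, removed under buffered fluoride, keeps base away from C16–H and strong acid away from C8=C9.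

16 ⇒ 11 + 14 (via 15). The C16–C17 bond and the lactone C19–O bond are cut. The forward reaction is a catalytic asymmetric Nozaki–Hiyama–Kishi addition of the (Z)-β-iodoenoate 14 to aldehyde 11; the alkoxide of the hydroxy ester 15 lactonises onto the cis ester. Against C15–C16 alkylation of a butenolide dienolate (no control of C16) or alkynylation followed by cuprate addition (two more steps), this cut builds the ring and sets C16 under catalyst control in one operation, as the last C–C bond. It asks for Si-face selectivity, retention of the Z alkenyl geometry and tolerance of the free C20–OH.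

11 ⇒ 10 ⇒ 9. These are functional-group changes only: the C16 aldehyde is released from a diethyl acetal, and C20 is reduced from the ester to the alcohol by DIBAL-H while no lactone is present.

9 ⇒ 3 + 8 (key). The C11–C12 bond is cut with allyl transposition. The forward reaction is a decarboxylative radical addition of acid 3 to the Baylis–Hillman acetate 8, followed by loss of acetate. Against a C13=C14 olefination or a C12–C13 carbometalation (both need three redox steps to turn sclareolide's carboxyl into a C12 nucleophile), this cut uses the carboxyl itself as the leaving group. The C26 product 9 arises from a C16 acid and a C13 acetate, with the E olefin and C20 in place. The forward reaction must attack through C11 and not C8, and must eliminate to the 2E isomer.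

8 ⇒ 7 ⇒ 5 + 6; 5 ⇐ 4. A Morita–Baylis–Hillman reaction of methyl acrylate (6) with 3,3-diethoxypropanal (5, from ester 4) gives 7, which is acetylated. The carbinol centre of 7 can be racemic because step 6 destroys it.

3 ⇒ 2 ⇒ 1. Acidic methanolysis of sclareolide ionises the tertiary C8–O bond and, under equilibrating conditions, should give the tetrasubstituted olefin ester 2; saponification gives 3. C5 and C10 are untouched.

14 ⇒ 13 ⇒ 12. Anti-hydroiodination of commercial methyl 4-hydroxybut-2-ynoate (12) gives 13, which is silylated.

## Roads not taken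

Alternative 1: (most obvious) Cut C13=C14 by a stabilised Wittig reaction between ylide A1 (from 1 via ester, alcohol, iodide and ylide alkylation) and the preformed butenolide aldehyde A2, giving ester A3. The C20 ester of A3 cannot then be reduced without destroying the lactone (hydride gives the lactol, which dehydrates to a furan), so the butenolide would have to be built after the olefination in a longer linear sequence. A2 is also a β-acyloxy aldehyde that can ring-open by E1cB and epimerise at C16 under hot Wittig conditions. The chosen plan reduces C20 before the lactone exists and needs no C12 nucleophile.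

Alternative 2: Cut C12–C13 by copper-catalysed anti-carbomagnesiation of alkynol A5 with the Grignard reagent from bromide A4; the magnesium chelate would give 10 directly with the right geometry. The terpenoid would, however, be the organometallic partner, normally used in excess under forcing conditions. Three steps are spent converting the existing carboxyl into a bromide, and A5 has a propargylic CH2 next to an acetal that can lose ethanol or isomerise to an allene in hot Grignard solution. The chosen plan uses the acid as the limiting reagent at room temperature.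

Alternative 3: Cut the C5–C10 and C9–C10 ring bonds and form both rings by a proton-initiated cationic bicyclisation of the acyclic polyene A6 (enoate olefin deactivated, so the cascade stops after two rings), giving 9. Termination by proton loss from the C8 cation gives Δ7, Δ8 and Δ8(17) isomers; enantiocontrol without an aryl terminator needs a stoichiometric chiral acid; and A6 needs its own multistep assembly of three trisubstituted olefins. Sclareolide already supplies the rings and C5/C10 in enantiopure form.

Key step: step 6

## Route

Step 1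
Reactants: 1 (+)-sclareolide
Product: 2 methyl 2-Dr-acetate
Conditions: conc. H2SO4 (cat.), MeOH, reflux, to equilibrium; AgNO3–SiO2 chromatography
Reagents that add atoms: methanol, CO
Why: Acid-catalysed methanolysis: ionisation of the tertiary C8–O bond, Fischer esterification and E1 proton loss. Under reversible protonation the olefin isomers should funnel to the tetrasubstituted C8=C9 isomer; C5 and C10 are not involved.

Step 2
Reactants: 2 methyl 2-Dr-acetate
Product: 3 2-Dr-acetic acid
Conditions: LiOH·H2O, THF/MeOH/H2O, 50 °C; then 1 M HCl, 0 °C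
Reagents that add atoms: lithium hydroxide, [Li+].[OH-]
Why: Saponification; cold, brief acidification avoids re-lactonisation at C8.

Step 3
Reactants: 4 ethyl 3,3-diethoxypropanoate
Product: 5 3,3-diethoxypropanal
Conditions: DIBAL-H (1.05 equiv), CH2Cl2, −78 °C; Rochelle salt
Reagents that add atoms: none
Why: Partial ester reduction by DIBAL-H through the aluminium hemiacetal, which is stable at −78 °C.

Step 4
Reactants: 5 3,3-diethoxypropanal; 6 methyl acrylate
Product: 7 methyl 5,5-diethoxy-3-hydroxy-2-methylidenepentanoate (racemic)
Conditions: quinuclidine (0.25 equiv), MeOH (0.75 equiv), excess 6, rt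
Reagents that add atoms: none
Why: Morita–Baylis–Hillman reaction. The new carbinol centre is racemic and is destroyed in step 6.

Step 5
Reactants: 7 methyl 5,5-diethoxy-3-hydroxy-2-methylidenepentanoate
Product: 8 methyl 3-acetoxy-5,5-diethoxy-2-methylidenepentanoate (racemic)
Conditions: Ac2O, pyridine, DMAP (cat.), CH2Cl2, 0 °C
Reagents that add atoms: acetic anhydride, CC(=O)OC(C)=O
Why: O-Acetylation turns the carbinol oxygen into the leaving group for the allyl transposition; low temperature avoids amine-induced 1,3-shift of the acetate.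

Step 6
Reactants: 3 2-Dr-acetic acid; 8 methyl 3-acetoxy-5,5-diethoxy-2-methylidenepentanoate
Product: 9 methyl (2E)-5,5-diethoxy-2-(2-Dr-ethyl)pent-2-enoate
Conditions: [Ir{dF(CF3)ppy}2(dtbbpy)]PF6 (1 mol%), K2HPO4 (1.2 equiv), 8 (2.5 equiv), degassed DMSO, 450 nm LEDs, 25 °C
Reagents that add atoms: none
Why: Proposed new method: a decarboxylative radical allyl transposition on a Morita–Baylis–Hillman acetate, extended to an ambident allyl radical from a β,γ-unsaturated acid; the closest known reaction type is the photoredox decarboxylative Giese addition/E1cB allylation of alkyl carboxylic acids and redox-active esters with Baylis–Hillman acetates. Excited Ir(III) oxidises the carboxylate of 3, CO2 is lost, and the C11 radical (allylic to C8=C9) adds through C11 to the CH2 terminus of 8; Ir(II) then reduces the α-ester radical to the enolate, which expels acetate, so the process is redox-neutral. No ring is closed and no stereocentre is formed; the stereochemical outcome is the C13=C14 geometry, set in the elimination by A(1,3) strain, which places the C14 hydrogen rather than C15 beside the enolate oxygens and so puts C15 cis to C12 and trans to the ester (2E). Regioselectivity at the allyl radical (C11 against C8) is required and should follow from C8 being a tertiary ring carbon flanked by the quaternary C10, and from C11 attack restoring the tetrasubstituted ring olefin. Chemoselectivity between acceptor and product is required: 8 is a 1,1-disubstituted acrylate with a leaving group, whereas 9 is a β-substituted trisubstituted enoate that should not accept a second radical; excess 8 suppresses dimerisation of the stabilised radical. The acetal is inert and C5 and C10 are not involved.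

Step 7
Reactants: 9 methyl (2E)-5,5-diethoxy-2-(2-Dr-ethyl)pent-2-enoate
Product: 10 (2E)-5,5-diethoxy-2-(2-Dr-ethyl)pent-2-en-1-ol
Conditions: DIBAL-H (2.5 equiv), CH2Cl2, −78 °C; Rochelle salt
Reagents that add atoms: none
Why: 1,2-Reduction of the enoate to the allylic alcohol, done before any lactone exists. The acetal and both olefins are inert at −78 °C and the olefin geometry is retained.

Step 8
Reactants: 10 (2E)-5,5-diethoxy-2-(2-Dr-ethyl)pent-2-en-1-ol
Product: 11 (3E)-4-(hydroxymethyl)-6-Dr-hex-3-enal
Conditions: 10% aq. oxalic acid on SiO2, CH2Cl2, rt; filtered and used at once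
Reagents that add atoms: water, O
Why: Mild heterogeneous acetal hydrolysis. C20–OH is trans to C15 across the olefin and cannot form a cyclic acetal; the β,γ-unsaturated aldehyde is not stored.

Step 9
Reactants: 12 methyl 4-hydroxybut-2-ynoate
Product: 13 methyl (2Z)-4-hydroxy-3-iodobut-2-enoate
Conditions: NaI, AcOH, 70 °C
Reagents that add atoms: sodium iodide, [Na+].[I-]
Why: Conjugate anti-hydroiodination of the ynoate puts iodine cis to the ester (Z). The hydroxymethyl group is then trans to the ester and cannot lactonise.

Step 10
Reactants: 13 methyl (2Z)-4-hydroxy-3-iodobut-2-enoate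
Product: 14 methyl (2Z)-4-[(tert-butyldimethylsilyl)oxy]-3-iodobut-2-enoate
Conditions: TBSCl, imidazole, CH2Cl2, 0 °C to rt
Reagents that add atoms: tert-butyldimethylsilyl chloride, CC(C)(C)[Si](C)(C)Cl
Why: Silylation of the primary alcohol; the silyl ether is removable at the end without base.

Step 11
Reactants: 11 (3E)-4-(hydroxymethyl)-6-Dr-hex-3-enal; 14 methyl (2Z)-4-[(tert-butyldimethylsilyl)oxy]-3-iodobut-2-enoate
Product: 16 (5R)-4-{[(tert-butyldimethylsilyl)oxy]methyl}-5-[(2E)-3-(hydroxymethyl)-5-Dr-pent-2-en-1-yl]furan-2(5H)-one, via open-chain Z-hydroxy enoate 15 (not isolated)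
Conditions: CrCl2 (15 mol%), chiral 2-(4-isopropyloxazolin-2-yl)aryl methanesulfonamide ligand, proton sponge; NiCl2·(2,9-dimethylphenanthroline) (2 mol%), Mn, Cp2ZrCl2, LiCl, MeCN, rt; aqueous work-up, SiO2
Reagents that add atoms: none
Why: Catalytic asymmetric Nozaki–Hiyama–Kishi coupling. The chiral Cr(III) sulfonamide complex should deliver the alkenyl group to the Si face of the aldehyde, which gives 16R under catalyst control, and organochromium reagents tolerate the free C20–OH. The alkenylchromium keeps its Z geometry, so the alkoxide of 15 lactonises onto the cis ester.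

Step 12
Reactants: 16 (5R)-4-{[(tert-butyldimethylsilyl)oxy]methyl}-5-[(2E)-3-(hydroxymethyl)-5-Dr-pent-2-en-1-yl]furan-2(5H)-one
Product: 17 (5R)-4-(hydroxymethyl)-5-[(2E)-3-(hydroxymethyl)-5-Dr-pent-2-en-1-yl]furan-2(5H)-one (target, CNP0238475.3)
Conditions: HF·pyridine, pyridine/THF, 0 °C
Reagents that add atoms: none
Why: Buffered fluoride desilylation; C16–H is not exposed to base and C8=C9 is not exposed to strong acid.

## Compound list

1 | (+)-sclareolide, (3aR,5aS,9aS,9bR)-3a,6,6,9a-tetramethyldecahydronaphtho[2,1-b]furan-2(1H)-one | O=C1C[C@@H]2[C@@]3(C)CCCC(C)(C)[C@@H]3CC[C@@]2(C)O1 | starting material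
2 | methyl 2-Dr-acetate | CC1=C(CC(=O)OC)[C@@]2(C)CCCC(C)(C)[C@@H]2CC1 | intermediate
3 | 2-Dr-acetic acid | CC1=C(CC(=O)O)[C@@]2(C)CCCC(C)(C)[C@@H]2CC1 | intermediate
4 | ethyl 3,3-diethoxypropanoate | CCOC(=O)CC(OCC)OCC | starting material
5 | 3,3-diethoxypropanal | O=CCC(OCC)OCC | intermediate
6 | methyl acrylate | C=CC(=O)OC | starting material
7 | methyl 5,5-diethoxy-3-hydroxy-2-methylidenepentanoate (racemic) | C=C(C(=O)OC)C(O)CC(OCC)OCC | intermediate
8 | methyl 3-acetoxy-5,5-diethoxy-2-methylidenepentanoate (racemic) | C=C(C(=O)OC)C(OC(C)=O)CC(OCC)OCC | intermediate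
9 | methyl (2E)-5,5-diethoxy-2-(2-Dr-ethyl)pent-2-enoate | CC1=C(CC/C(=C\CC(OCC)OCC)C(=O)OC)[C@@]2(C)CCCC(C)(C)[C@@H]2CC1 | intermediate
10 | (2E)-5,5-diethoxy-2-(2-Dr-ethyl)pent-2-en-1-ol | CC1=C(CC/C(=C\CC(OCC)OCC)CO)[C@@]2(C)CCCC(C)(C)[C@@H]2CC1 | intermediate
11 | (3E)-4-(hydroxymethyl)-6-Dr-hex-3-enal | CC1=C(CC/C(=C\CC=O)CO)[C@@]2(C)CCCC(C)(C)[C@@H]2CC1 | intermediate
12 | methyl 4-hydroxybut-2-ynoate | COC(=O)C#CCO | starting material
13 | methyl (2Z)-4-hydroxy-3-iodobut-2-enoate | COC(=O)/C=C(\I)CO | intermediate
14 | methyl (2Z)-4-[(tert-butyldimethylsilyl)oxy]-3-iodobut-2-enoate | COC(=O)/C=C(\I)CO[Si](C)(C)C(C)(C)C | intermediate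
15 | methyl (2Z,4R,6E)-3-{[(tert-butyldimethylsilyl)oxy]methyl}-4-hydroxy-7-(hydroxymethyl)-9-Dr-nona-2,6-dienoate | CC1=C(CC/C(=C\C[C@@H](O)/C(CO[Si](C)(C)C(C)(C)C)=C\C(=O)OC)CO)[C@@]2(C)CCCC(C)(C)[C@@H]2CC1 | intermediate (not isolated)
16 | (5R)-4-{[(tert-butyldimethylsilyl)oxy]methyl}-5-[(2E)-3-(hydroxymethyl)-5-Dr-pent-2-en-1-yl]furan-2(5H)-one | CC1=C(CC/C(=C\C[C@H]2OC(=O)C=C2CO[Si](C)(C)C(C)(C)C)CO)[C@@]2(C)CCCC(C)(C)[C@@H]2CC1 | intermediate
17 | (5R)-4-(hydroxymethyl)-5-[(2E)-3-(hydroxymethyl)-5-Dr-pent-2-en-1-yl]furan-2(5H)-one | CC1=C(CC/C(=C\C[C@H]2OC(=O)C=C2CO)CO)[C@@]2(C)CCCC(C)(C)[C@@H]2CC1 | target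

## Step count and least certain steps

Total: 12 steps. Longest linear sequence: 8 steps (3, 4, 5, 6, 7, 8, 11, 12).

**Step 6 (key step, proposed new method).** The stabilised allyl radical may add too slowly, so that radical dimerisation or back-reduction to the hydrocarbon competes. Attack could occur in part through C8. The elimination could lose E selectivity, and the carboxylate could slowly displace the acetate of 8 in an SN2′ background reaction. The fallback uses known chemistry and sets out from 2. LiAlH4 reduction gives 2-Dr-ethanol F1. Iodine, triphenylphosphine and imidazole give 1-(2-iodoethyl)-Dr F2. Alkylation of sodium trimethyl phosphonoacetate with F2 gives methyl 2-(dimethoxyphosphoryl)-4-Dr-butanoate F3. Horner–Wadsworth–Emmons reaction of F3 with aldehyde 5 (NaH, THF) should give 9 as the major E isomer after separation. The fallback returns to the route at 9.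

**Step 1.** Equilibration may stop short of the tetrasubstituted isomer (proton loss from C7 or the C8 methyl), or the cation may re-close to the C8-epimeric lactone. Isomeric acids would give non-allylic radicals in step 6. The fallback sets out from 1 and is regiospecific. Selenation of the lactone enolate (LDA, PhSeBr) should give 11α-(phenylselanyl)sclareolide F4. Oxidation with H2O2 and syn-elimination towards C9–H gives 9(11)-dehydrosclareolide F5. Reductive cleavage of its allylic C8–O bond (SmI2, THF/HMPA, t-BuOH, −78 °C), with kinetic α-protonation of the dienolate, gives acid 3 directly. The fallback returns at 3.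

**Step 11.** Facial selectivity at the α-unbranched aldehyde may be insufficient, and C16 epimers would be hard to separate because the stereocentres are remote. The alkenylchromium could partly lose its Z geometry (no lactonisation), and 11 could isomerise to the conjugated enal. The fallback sets out from 11. Zinc–ProPhenol-catalysed addition of methyl propiolate (Me2Zn, toluene) gives methyl (4R,6E)-4-hydroxy-7-(hydroxymethyl)-9-Dr-non-6-en-2-ynoate F6. Syn conjugate addition of the cuprate made from tributyl[(1-ethoxyethoxy)methyl]stannane (BuLi, CuBr·SMe2, −78 °C), with lactonisation, gives (5R)-4-[(1-ethoxyethoxy)methyl]-5-[(2E)-3-(hydroxymethyl)-5-Dr-pent-2-en-1-yl]furan-2(5H)-one F7. PPTS in methanol removes the acetal and gives 17. The fallback returns at 17.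

**Step 8.** Acid may move the C13=C14 bond into conjugation with the new aldehyde or ionise the allylic C20–OH. The fallback sets out from 10. Silylation (TBSCl, imidazole) gives tert-butyl{[(2E)-5,5-diethoxy-2-(2-Dr-ethyl)pent-2-en-1-yl]oxy}dimethylsilane F8. Non-acidic acetal cleavage through the collidinium salt (TESOTf, 2,4,6-collidine, then water) gives (3E)-4-{[(tert-butyldimethylsilyl)oxy]methyl}-6-Dr-hex-3-enal F9. The coupling of step 11 with 14 gives (5R)-4-{[(tert-butyldimethylsilyl)oxy]methyl}-5-[(2E)-3-{[(tert-butyldimethylsilyl)oxy]methyl}-5-Dr-pent-2-en-1-yl]furan-2(5H)-one F10. HF·pyridine removes both silyl groups and gives 17. The fallback returns at 17.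

**Step 4.** Under amine catalysis 5 may lose ethanol by E1cB, and turnover with an aliphatic aldehyde may be slow. The fallback sets out from 5. Preformed [α-(methoxycarbonyl)vinyl]diisobutylaluminium (methyl propiolate, DIBAL-H, N-methylmorpholine N-oxide, THF, 0 °C) adds to the aldehyde without amine base and gives 7. The fallback returns at 7 and makes no new isolated compound.

## Further compounds

F1 | step 6 | 2-Dr-ethanol | CC1=C(CCO)[C@@]2(C)CCCC(C)(C)[C@@H]2CC1
F2 | step 6 | 1-(2-iodoethyl)-Dr | CC1=C(CCI)[C@@]2(C)CCCC(C)(C)[C@@H]2CC1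
F3 | step 6 | methyl 2-(dimethoxyphosphoryl)-4-Dr-butanoate | CC1=C(CCC(C(=O)OC)P(=O)(OC)OC)[C@@]2(C)CCCC(C)(C)[C@@H]2CC1
F4 | step 1 | 11α-(phenylselanyl)sclareolide | O=C1[C@@H]([Se]c4ccccc4)[C@@H]2[C@@]3(C)CCCC(C)(C)[C@@H]3CC[C@@]2(C)O1
F5 | step 1 | 9(11)-dehydrosclareolide | O=C1C=C2[C@@]3(C)CCCC(C)(C)[C@@H]3CC[C@@]2(C)O1
F6 | step 11 | methyl (4R,6E)-4-hydroxy-7-(hydroxymethyl)-9-Dr-non-6-en-2-ynoate | CC1=C(CC/C(=C\C[C@@H](O)C#CC(=O)OC)CO)[C@@]2(C)CCCC(C)(C)[C@@H]2CC1
F7 | step 11 | (5R)-4-[(1-ethoxyethoxy)methyl]-5-[(2E)-3-(hydroxymethyl)-5-Dr-pent-2-en-1-yl]furan-2(5H)-one | CC1=C(CC/C(=C\C[C@H]2OC(=O)C=C2COC(C)OCC)CO)[C@@]2(C)CCCC(C)(C)[C@@H]2CC1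
F8 | step 8 | tert-butyl{[(2E)-5,5-diethoxy-2-(2-Dr-ethyl)pent-2-en-1-yl]oxy}dimethylsilane | CC1=C(CC/C(=C\CC(OCC)OCC)CO[Si](C)(C)C(C)(C)C)[C@@]2(C)CCCC(C)(C)[C@@H]2CC1
F9 | step 8 | (3E)-4-{[(tert-butyldimethylsilyl)oxy]methyl}-6-Dr-hex-3-enal | CC1=C(CC/C(=C\CC=O)CO[Si](C)(C)C(C)(C)C)[C@@]2(C)CCCC(C)(C)[C@@H]2CC1
F10 | step 8 | (5R)-4-{[(tert-butyldimethylsilyl)oxy]methyl}-5-[(2E)-3-{[(tert-butyldimethylsilyl)oxy]methyl}-5-Dr-pent-2-en-1-yl]furan-2(5H)-one | CC1=C(CC/C(=C\C[C@H]2OC(=O)C=C2CO[Si](C)(C)C(C)(C)C)CO[Si](C)(C)C(C)(C)C)[C@@]2(C)CCCC(C)(C)[C@@H]2CC1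
F0 | step 4 | none | none
A1 | alternative 1 | methyl 4-Dr-2-(triphenyl-λ5-phosphanylidene)butanoate | CC1=C(CCC(=P(c3ccccc3)(c3ccccc3)c3ccccc3)C(=O)OC)[C@@]2(C)CCCC(C)(C)[C@@H]2CC1
A2 | alternative 1 | 2-[(2R)-3-{[(tert-butyldimethylsilyl)oxy]methyl}-5-oxo-2,5-dihydrofuran-2-yl]acetaldehyde | O=CC[C@H]1OC(=O)C=C1CO[Si](C)(C)C(C)(C)C
A3 | alternative 1 | methyl (2E)-2-(2-Dr-ethyl)-4-[(2R)-3-{[(tert-butyldimethylsilyl)oxy]methyl}-5-oxo-2,5-dihydrofuran-2-yl]but-2-enoate | CC1=C(CC/C(=C\C[C@H]2OC(=O)C=C2CO[Si](C)(C)C(C)(C)C)C(=O)OC)[C@@]2(C)CCCC(C)(C)[C@@H]2CC1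
A4 | alternative 2 | 1-(2-bromoethyl)-Dr | CC1=C(CCBr)[C@@]2(C)CCCC(C)(C)[C@@H]2CC1
A5 | alternative 2 | 5,5-diethoxypent-2-yn-1-ol | OCC#CCC(OCC)OCC
A6 | alternative 3 | methyl (2E)-5,5-diethoxy-2-[(3E,7E)-4,8,12-trimethyltrideca-3,7,11-trien-1-yl]pent-2-enoate | CC(C)=CCC/C(C)=C/CC/C(C)=C/CC/C(=C\CC(OCC)OCC)C(=O)OC
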